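The triaryl diether is cut at the ether joining ring A (the 4-allyl-2-methoxyphenoxy end) to the central ring B. Ring A C1 is the oxygen-bearing carbon of eugenol, so that carbon is converted into a boronic acid and the ether oxygen is supplied by ring B. Its less hindered catechol oxygen, which has a single ortho substituent, is the only free hydroxyl of the phenol partner; the flanked oxygen is masked as a MOM acetal. A room-temperature oxidative copper coupling joins the two in one operation and leaves every allyl group unconjugated. Ring C is then attached at the unmasked hindered oxygen with the MOM-protected bromide that also supplies ring B.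

Key step: step 8

Remark: ring A is the 4-allyl-2-methoxyphenoxy end, ring B the central ring, ring C the phenolic end ring. The target has no stereocentre; dienones 8 and 9 are transient racemates. Air (O2) is taken as the terminal oxidant in step 8.

Step 1
Reactants: 1 eugenol (4-allyl-2-methoxyphenol)
Product: 2 4-allyl-2-methoxyphenyl trifluoromethanesulfonate
Conditions: Tf2O (1.2 equiv), pyridine, CH2Cl2, 0 °C → rt
Reagents that add atoms: trifluoromethanesulfonic anhydride, O=S(=O)(OS(=O)(=O)C(F)(F)F)C(F)(F)F
Why: O-sulfonylation of the phenol (aryl triflate formation) is fast at 0 °C and leaves the allyl group and the methyl ether untouched.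

Step 2
Reactants: 2 4-allyl-2-methoxyphenyl trifluoromethanesulfonate; 3 bis(pinacolato)diboron
Product: 4 2-(4-allyl-2-methoxyphenyl)-4,4,5,5-tetramethyl-1,3,2-dioxaborolane
Conditions: PdCl2(dppf) (3 mol%), KOAc (3 equiv), 1,4-dioxane, 80 °C, Ar
Reagents that add atoms: none
Why: Miyaura borylation (oxidative addition of zerovalent palladium into the C–OTf bond, acetate-assisted transmetalation with 3, reductive elimination) is routine for aryl triflates, and KOAc is too weak a base to shift the allyl double bond.

Step 3
Reactants: 4 2-(4-allyl-2-methoxyphenyl)-4,4,5,5-tetramethyl-1,3,2-dioxaborolane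
Product: 5 (4-allyl-2-methoxyphenyl)boronic acid
Conditions: NaIO4 (3 equiv), NH4OAc (3 equiv), acetone/H2O 1:1, rt
Reagents that add atoms: water, O
Why: Oxidative deprotection of a pinacol boronate: periodate cleaves the pinacol freed in the hydrolysis equilibrium to acetone and so pulls the ester over to the boronic acid, while periodate alone does not attack a terminal alkene.

Step 4
Reactants: 6 2-bromo-6-methoxyphenol
Product: 7 2-(allyloxy)-1-bromo-3-methoxybenzene
Conditions: allyl bromide (1.3 equiv), K2CO3 (2 equiv), acetone, reflux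
Reagents that add atoms: allyl bromide, C=CCBr
Why: Williamson ether synthesis of an acidic, ortho-halogenated phenol with a reactive allylic halide.

Step 5
Reactants: 7 2-(allyloxy)-1-bromo-3-methoxybenzene
Product: 10 4-allyl-2-bromo-6-methoxyphenol, via ortho-allyl dienone 8 (not isolated), via para-allyl dienone 9 (not isolated)
Conditions: N,N-diethylaniline, 195 °C, Ar, sealed tube
Reagents that add atoms: none
Why: para-Claisen rearrangement: the aromatic Claisen [3,3] shift places allyl on a blocked ortho carbon (drawn for the methoxy-bearing one), the dienone cannot enolise and passes the allyl group on to the free para carbon by a Cope [3,3] shift, and tautomerisation of 9 restores the phenol.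

Step 6
Reactants: 10 4-allyl-2-bromo-6-methoxyphenol
Product: 11 5-allyl-1-bromo-3-methoxy-2-(methoxymethoxy)benzene
Conditions: MOMCl (1.5 equiv), iPr2NEt (2 equiv), CH2Cl2, 0 °C → rt
Reagents that add atoms: chloromethyl methyl ether, COCCl
Why: MOM protection (O-alkylation of the phenol by the highly electrophilic α-chloro ether) proceeds even on a phenol with two ortho substituents.

Step 7
Reactants: 11 5-allyl-1-bromo-3-methoxy-2-(methoxymethoxy)benzene
Product: 14 5-allyl-3-methoxy-2-(methoxymethoxy)phenol, via aryllithium 12 (not isolated), via lithium aryltrimethoxyborate 13 (not isolated)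
Conditions: n-BuLi (1.05 equiv), THF, −78 °C; B(OMe)3 (1.5 equiv), −78 → 0 °C; AcOH, 30% H2O2, 0 °C → rt
Reagents that add atoms: hydrogen peroxide, OO (the new phenol oxygen); n-butyllithium, [Li]CCCC, and trimethyl borate, COB(OC)OC, leave atoms only in intermediates 12 and 13
Why: Bromine–lithium exchange (faster at −78 °C than deprotonation of the allylic CH2 and helped by the ortho MOM oxygen), borylation and peroxide-induced 1,2-aryl shift from boron to oxygen (ipso-hydroxylation) replace Br by OH at the same carbon.

Step 8
Reactants: 5 (4-allyl-2-methoxyphenyl)boronic acid; 14 5-allyl-3-methoxy-2-(methoxymethoxy)phenol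
Product: 15 5-allyl-1-(4-allyl-2-methoxyphenoxy)-3-methoxy-2-(methoxymethoxy)benzene
Conditions: Cu(OAc)2 (1.0 equiv), pyridine (5 equiv), powdered 4 Å MS, CH2Cl2, dry air, rt; 5 (2.5 equiv) added in portions
Reagents that add atoms: none
Why: Chan–Lam oxidative C–O coupling: phenol 14 binds Cu(OAc)2 as a divalent copper phenoxide, the aryl group of 5 passes from boron to copper, oxidation gives an aryl trivalent copper phenoxide, and C–O reductive elimination forms the ring A C1–O bond while O2 returns the reduced copper to the divalent state. The closest known reaction type is the Cu(OAc)2/amine O-arylation of phenols with arylboronic acids, which accepts ortho-alkoxy groups on both partners. No ring is closed and no stereocentre is formed. Site selectivity between the two catechol oxygens of ring B is required and is secured because the flanked oxygen carries the MOM acetal, so 14 offers a single free hydroxyl with one ortho substituent. Molecular sieves and portionwise excess of 5 should hold back hydroxylation and protodeboronation of the boronic acid. Room temperature and pyridine as the only base should keep all allyl groups out of conjugation and the MOM acetal intact.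

Step 9
Reactants: 15 5-allyl-1-(4-allyl-2-methoxyphenoxy)-3-methoxy-2-(methoxymethoxy)benzene
Product: 16 4-allyl-2-(4-allyl-2-methoxyphenoxy)-6-methoxyphenol
Conditions: conc. HCl (cat.), MeOH, 45 °C
Reagents that add atoms: none
Why: Acid-catalysed acetal exchange with methanol (MOM cleavage) frees the flanked phenol; diaryl ether, methyl ethers and isolated alkenes are inert to dilute acid.

Step 10
Reactants: 16 4-allyl-2-(4-allyl-2-methoxyphenoxy)-6-methoxyphenol; 11 5-allyl-1-bromo-3-methoxy-2-(methoxymethoxy)benzene
Product: 17 5-allyl-1-[4-allyl-2-(4-allyl-2-methoxyphenoxy)-6-methoxyphenoxy]-3-methoxy-2-(methoxymethoxy)benzene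
Conditions: CuI (cuprous iodide, 10 mol%), picolinic acid (20 mol%), K3PO4 (2 equiv), DMSO, 90 °C, Ar
Reagents that add atoms: none
Why: Ullmann diaryl ether synthesis through a picolinate-ligated monovalent copper phenoxide, a ligand system suited to phenols with two ortho substituents and to ortho-substituted aryl bromides; phosphate is too weak a base to isomerise the allyl groups and the MOM acetal is base-stable.

Step 11
Reactants: 17 5-allyl-1-[4-allyl-2-(4-allyl-2-methoxyphenoxy)-6-methoxyphenoxy]-3-methoxy-2-(methoxymethoxy)benzene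
Product: 18 4-allyl-2-[4-allyl-2-(4-allyl-2-methoxyphenoxy)-6-methoxyphenoxy]-6-methoxyphenol (target)
Conditions: conc. HCl (cat.), MeOH, 45 °C
Reagents that add atoms: none
Why: Acid-catalysed MOM cleavage by acetal exchange, the same mild deprotection as in step 9, ends the route without heat or base on the trimer.

Compound list
1 | eugenol (4-allyl-2-methoxyphenol) | C=CCc1ccc(O)c(OC)c1 | starting material
2 | 4-allyl-2-methoxyphenyl trifluoromethanesulfonate | C=CCc1ccc(OS(=O)(=O)C(F)(F)F)c(OC)c1 | intermediate
3 | bis(pinacolato)diboron | CC1(C)OB(OC1(C)C)B1OC(C)(C)C(C)(C)O1 | starting material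
4 | 2-(4-allyl-2-methoxyphenyl)-4,4,5,5-tetramethyl-1,3,2-dioxaborolane | C=CCc1ccc(B2OC(C)(C)C(C)(C)O2)c(OC)c1 | intermediate
5 | (4-allyl-2-methoxyphenyl)boronic acid | C=CCc1ccc(B(O)O)c(OC)c1 | intermediate
6 | 2-bromo-6-methoxyphenol | COc1cccc(Br)c1O | starting material
7 | 2-(allyloxy)-1-bromo-3-methoxybenzene | C=CCOc1c(Br)cccc1OC | intermediate
8 | 6-allyl-2-bromo-6-methoxycyclohexa-2,4-dien-1-one (racemic) | C=CCC1(OC)C=CC=C(Br)C1=O | intermediate (not isolated)
9 | 4-allyl-2-bromo-6-methoxycyclohexa-2,5-dien-1-one (racemic) | C=CCC1C=C(OC)C(=O)C(Br)=C1 | intermediate (not isolated)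
10 | 4-allyl-2-bromo-6-methoxyphenol | C=CCc1cc(Br)c(O)c(OC)c1 | intermediate
11 | 5-allyl-1-bromo-3-methoxy-2-(methoxymethoxy)benzene | C=CCc1cc(Br)c(OCOC)c(OC)c1 | intermediate
12 | [5-allyl-3-methoxy-2-(methoxymethoxy)phenyl]lithium | [Li]c1cc(CC=C)cc(OC)c1OCOC | intermediate (not isolated)
13 | lithium [5-allyl-3-methoxy-2-(methoxymethoxy)phenyl]trimethoxyborate | [Li+].CO[B-](OC)(OC)c1cc(CC=C)cc(OC)c1OCOC | intermediate (not isolated)
14 | 5-allyl-3-methoxy-2-(methoxymethoxy)phenol | C=CCc1cc(O)c(OCOC)c(OC)c1 | intermediate
15 | 5-allyl-1-(4-allyl-2-methoxyphenoxy)-3-methoxy-2-(methoxymethoxy)benzene | C=CCc1ccc(Oc2cc(CC=C)cc(OC)c2OCOC)c(OC)c1 | intermediate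
16 | 4-allyl-2-(4-allyl-2-methoxyphenoxy)-6-methoxyphenol | C=CCc1ccc(Oc2cc(CC=C)cc(OC)c2O)c(OC)c1 | intermediate
17 | 5-allyl-1-[4-allyl-2-(4-allyl-2-methoxyphenoxy)-6-methoxyphenoxy]-3-methoxy-2-(methoxymethoxy)benzene | C=CCc1ccc(Oc2cc(CC=C)cc(OC)c2Oc2cc(CC=C)cc(OC)c2OCOC)c(OC)c1 | intermediate
18 | 4-allyl-2-[4-allyl-2-(4-allyl-2-methoxyphenoxy)-6-methoxyphenoxy]-6-methoxyphenol | C=CCc1ccc(Oc2cc(CC=C)cc(OC)c2Oc2cc(CC=C)cc(OC)c2O)c(OC)c1 | target

Total step count: 11 (bromide 11 is used twice, in steps 7 and 10).
Longest linear sequence: 8 steps (steps 4, 5, 6, 7, 8, 9, 10, 11 from 2-bromo-6-methoxyphenol 6); the boronic acid branch is 3 steps.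

Steps most likely to fail

1. Step 8 (Chan–Lam coupling). With an ortho-methoxy boronic acid and an ortho-alkoxy phenol, aryl transfer to copper may be slower than protodeboronation and oxidative hydroxylation of the boronic acid, so the phenol would be left unreacted. Fallback: the same ether is made with the polarity reversed, by an Ullmann coupling in which eugenol 1 is the phenol and bromide 11 the aryl donor (CuI, picolinic acid, K3PO4, DMSO, 90 °C). This forms the ring B C–O bond instead of the ring A C1–O bond and should give 15 directly. It sets out from 1 and 11 and comes back at 15; no new compound is made (F0).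

2. Step 10 (Ullmann coupling). Oxidative addition of the electron-rich, ortho-substituted bromide and approach of the doubly flanked phenoxide may be too slow, so that hydrodebromination of the bromide and catalyst decay take over. Fallback: the ring B–ring C ether is made by nucleophilic aromatic substitution, setting out from 16 and coming back at the target 18.
   - Phenol 16 and 2-fluoro-6-methoxybenzaldehyde (K2CO3, DMF, 90 °C; the ortho formyl group activates fluoride displacement) should give 2-[4-allyl-2-(4-allyl-2-methoxyphenoxy)-6-methoxyphenoxy]-6-methoxybenzaldehyde F1.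
   - Dakin-type oxidation (30% H2O2, cat. H2SO4, MeOH, rt; isolated alkenes are not touched) should pass through 2-[4-allyl-2-(4-allyl-2-methoxyphenoxy)-6-methoxyphenoxy]-6-methoxyphenyl formate F2 (not isolated), which methanol cleaves to 2-[4-allyl-2-(4-allyl-2-methoxyphenoxy)-6-methoxyphenoxy]-6-methoxyphenol F3.
   - Allyl bromide and K2CO3 in acetone should give 5-allyl-2-[2-(allyloxy)-3-methoxyphenoxy]-1-(4-allyl-2-methoxyphenoxy)-3-methoxybenzene F4.
   - para-Claisen rearrangement (N,N-diethylaniline, 190 °C) through the ortho-allyl dienone F5 and the para-allyl dienone F6 (neither isolated) should give 18.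

3. Step 5 (para-Claisen rearrangement). At the dienone stage, loss of bromine from the bromine-bearing ortho carbon or intermolecular allyl transfer may compete with the Cope shift, and prolonged heating may degrade the material. Fallback: compound 10 is reached from eugenol 1 by bromination and zinc debromination. Br2 (2 equiv, CH2Cl2, 0 °C) first adds across the alkene to give 4-(2,3-dibromopropyl)-2-methoxyphenol F7 (not isolated) and then substitutes ortho to the hydroxyl to give 2-bromo-4-(2,3-dibromopropyl)-6-methoxyphenol F8. Zn dust in AcOH/EtOH at rt removes the vicinal dibromide, restores the allyl group and leaves the aryl bromide, which should give 10. It sets out from 1 and comes back at 10.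

Further compounds
F0 | step 8 | none | none
F1 | step 10 | 2-[4-allyl-2-(4-allyl-2-methoxyphenoxy)-6-methoxyphenoxy]-6-methoxybenzaldehyde | C=CCc1ccc(Oc2cc(CC=C)cc(OC)c2Oc2cccc(OC)c2C=O)c(OC)c1
F2 | step 10 | 2-[4-allyl-2-(4-allyl-2-methoxyphenoxy)-6-methoxyphenoxy]-6-methoxyphenyl formate | C=CCc1ccc(Oc2cc(CC=C)cc(OC)c2Oc2cccc(OC)c2OC=O)c(OC)c1
F3 | step 10 | 2-[4-allyl-2-(4-allyl-2-methoxyphenoxy)-6-methoxyphenoxy]-6-methoxyphenol | C=CCc1ccc(Oc2cc(CC=C)cc(OC)c2Oc2cccc(OC)c2O)c(OC)c1
F4 | step 10 | 5-allyl-2-[2-(allyloxy)-3-methoxyphenoxy]-1-(4-allyl-2-methoxyphenoxy)-3-methoxybenzene | C=CCc1ccc(Oc2cc(CC=C)cc(OC)c2Oc2cccc(OC)c2OCC=C)c(OC)c1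
F5 | step 10 | 6-allyl-2-[4-allyl-2-(4-allyl-2-methoxyphenoxy)-6-methoxyphenoxy]-6-methoxycyclohexa-2,4-dien-1-one (racemic) | C=CCc1ccc(Oc2cc(CC=C)cc(OC)c2OC2=CC=CC(CC=C)(OC)C2=O)c(OC)c1
F6 | step 10 | 4-allyl-2-[4-allyl-2-(4-allyl-2-methoxyphenoxy)-6-methoxyphenoxy]-6-methoxycyclohexa-2,5-dien-1-one (racemic) | C=CCc1ccc(Oc2cc(CC=C)cc(OC)c2OC2=CC(CC=C)C=C(OC)C2=O)c(OC)c1
F7 | step 5 | 4-(2,3-dibromopropyl)-2-methoxyphenol (racemic) | COc1cc(CC(Br)CBr)ccc1O
F8 | step 5 | 2-bromo-4-(2,3-dibromopropyl)-6-methoxyphenol (racemic) | COc1cc(CC(Br)CBr)cc(Br)c1O
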